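**Retrosynthetic overview**
- Last bond: the C8–O angelate by acyl transfer. Before it, the ten-membered carbocycle is closed by an intramolecular Nozaki–Hiyama allylation (C7–C8), which also sets C7, C8 and the exocyclic methylene.
- The furanone ring (O–C3 bond) comes from a Z-vinyl iodide, CO and a tertiary propargylic alcohol: carbonylative alkynylation, then amine-mediated cycloisomerisation.
- The lactone ring (O–C12 bond) and C6 come from an enantioselective, desymmetrising carbonylative lactonisation of a prochiral bis(Z-iodovinyl)carbinol (proposed new method).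
- The carbinol is made from two propargyl silyl ethers and ethyl formate; C10 comes from Sharpless epoxidation and hydride opening of (E)-3-methylpent-2-en-4-yn-1-ol.
- Ring order: butenolide (the future lactone), then furanone, then the ten-membered ring.

Assumption: germacrane numbering is used for late intermediates (C1 ketone, C2=C3, C4=C5, C6–O, C7, C8, C9, C10 quaternary, C11=C13, C12 lactone C=O, C14 methyl, C15 CH2OAc), and DTBM-SEGPHOS is used as whichever ligand antipode gives (S)-7 in step 3. TBS = tert-butyldimethylsilyl.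

**Step 1**
Reactants: 1 tert-butyldimethyl(prop-2-yn-1-yloxy)silane (2 equiv); 2 ethyl formate
Product: 4 1,7-bis(TBS-oxy)hepta-2,5-diyn-4-ol, via lithium acetylide 3 (not isolated)
Conditions: n-BuLi, THF, −78 °C; then 2, −78 → 0 °C; aq NH4Cl
Reagents that add atoms: none
Why: Double addition of a lithium acetylide to a formate ester gives the symmetric, achiral bis-propargylic carbinol in one operation.

**Step 2**
Reactants: 4
Product: 6 (2Z,5Z)-1,7-bis(TBS-oxy)-2,6-diiodohepta-2,5-dien-4-ol, via disodium bis(alkenyl)alanate 5 (not isolated)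
Conditions: NaAlH2(OCH2CH2OMe)2, THF, 0 °C → rt; then I2, THF, −78 → 0 °C
Reagents that add atoms: iodine, II
Why: Alkoxide-directed trans-hydroalumination of both propargylic alkynes puts aluminium on the carbons remote from the carbinol, and iodinolysis with retention gives the (Z,Z)-bis(iodoalkene); the carbinol carbon stays prochiral.

**Step 3**
Reactants: 6
Product: 7 (S)-3-(TBS-oxymethyl)-5-[(Z)-3-(TBS-oxy)-2-iodoprop-1-en-1-yl]furan-2(5H)-one
Conditions: Pd(OAc)2 (5 mol %), DTBM-SEGPHOS (6 mol %; ligand antipode chosen for (S)-7), CO (1 atm), K2CO3, toluene, 25 °C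
Reagents that add atoms: carbon monoxide, [C-]#[O+]
Why: Proposed new method: an enantioselective, desymmetrising carbonylative lactonisation in which a zerovalent palladium–bisphosphine catalyst, steered by the free carbinol OH, inserts into one of the two enantiotopic C–I bonds, CO insertion gives an acylpalladium, and the carbinol oxygen closes the butenolide C–O bond, so that C6 becomes a stereocentre while the untouched arm keeps its iodide; the closest known reaction types are the (achiral) palladium-catalysed carbonylative lactonisation of (Z)-3-iodoallylic alcohols and enantiotopic-group-selective cross-couplings of prochiral bis(alkenyl triflates).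

**Step 4**
Reactants: 8 (E)-3-methylpent-2-en-4-yn-1-ol
Product: 9 [(2S,3S)-3-ethynyl-3-methyloxiran-2-yl]methanol
Conditions: Ti(OiPr)4 (10 mol %), L-(+)-DET (12 mol %), t-BuOOH, 4 Å MS, CH2Cl2, −20 °C
Reagents that add atoms: tert-butyl hydroperoxide, CC(C)(C)OO
Why: Sharpless asymmetric epoxidation; with L-(+)-tartrate the (E)-3,3-disubstituted allylic alcohol is epoxidised on the same face as geraniol, which fixes the future C10 as the (3S)-epoxide carbon.

**Step 5**
Reactants: 9
Product: 10 (R)-3-methylpent-4-yne-1,3-diol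
Conditions: NaAlH2(OCH2CH2OMe)2, THF, 0 °C → rt
Reagents that add atoms: none
Why: Hydroxyl-directed hydride delivery (reductive opening of a 2,3-epoxy alcohol to a 1,3-diol) attacks C2 only, so the quaternary C–O bond is retained and the tertiary carbinol is (R).

**Step 6**
Reactants: 10
Product: 12 (R)-5,5-dimethoxy-3-methylpent-1-yn-3-ol, via hydroxy aldehyde 11 (not isolated)
Conditions: TEMPO (10 mol %), PhI(OAc)2, CH2Cl2, rt; then HC(OMe)3, MeOH, PPTS, rt
Reagents that add atoms: trimethyl orthoformate, COC(OC)OC; methanol, CO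
Why: Oxoammonium oxidation is selective for the primary over the tertiary alcohol, and the sensitive β-hydroxy aldehyde is trapped at once by acid-catalysed acetalisation; the stereocentre is not involved.

**Step 7**
Reactants: 7; 12
Product: 15 (R)-3-(TBS-oxymethyl)-5-{(Z)-2-[(R)-5-(2,2-dimethoxyethyl)-5-methyl-4-oxo-4,5-dihydrofuran-2-yl]-3-(TBS-oxy)prop-1-en-1-yl}furan-2(5H)-one, via ynone 13 (not isolated), via enaminone 14 (not isolated)
Conditions: PdCl2(PPh3)2 (5 mol %), CuI (5 mol %), Et3N, CO (1 atm), THF, rt; then Et2NH (1.5 equiv), EtOH, 0 °C; then AcOH, H2O, 0 °C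
Reagents that add atoms: carbon monoxide, [C-]#[O+]
Why: Carbonylative Sonogashira coupling (oxidative addition with retention of the Z-olefin) gives the γ-hydroxy ynone, and the classical amine-mediated 3(2H)-furanone synthesis (Et2NH conjugate addition, then acid-promoted attack of the tertiary hydroxyl on the vinylogous amide carbonyl) closes the O–C3 bond with the ketone transposed to C1; no stereocentre is touched.

**Step 8**
Reactants: 15
Product: 17 the C13,C15-diacetate of 15 (both TBS ethers replaced by acetates), via diol 16 (not isolated)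
Conditions: Et3N·3HF, MeCN, rt; then Ac2O, pyridine, 0 °C → rt
Reagents that add atoms: acetic anhydride, CC(=O)OC(C)=O
Why: Fluoride removes both primary silyl ethers while the dimethyl acetal and the lactone survive, and the two primary allylic alcohols are acetylated in the same flask (desilylation, then acylation).

**Step 9**
Reactants: 17
Product: 18 the C13 bromide (3-bromomethyl butenolide) that keeps the C15 acetate and the acetal
Conditions: MgBr2·OEt2 (3 equiv), THF, rt
Reagents that add atoms: magnesium bromide, [Mg+2].[Br-].[Br-]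
Why: Lewis-acid-assisted SN2′/SN2′ halide exchange of a Morita–Baylis–Hillman-type acetate: bromide adds to the butenolide β-carbon and expels the C13 acetate, whereas the C15 acetate sits on an olefin only weakly activated through the vinylogous ester and is left alone.

**Step 10**
Reactants: 18
Product: 19 the C8 aldehyde (2-oxoethyl side chain on the furanone) bearing the allylic bromide
Conditions: TFA, H2O, CH2Cl2, 0 °C
Reagents that add atoms: water, O
Why: Mild aqueous-acid hydrolysis of the dimethyl acetal frees the aldehyde without base, which avoids β-elimination of the furanone oxygen; the allylic bromide and the acetate tolerate it.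

**Step 11**
Reactants: 19
Product: 20 (4Z,6R,7R,8S,10R)-15-acetoxy-8-hydroxy-1-oxo-3,10-epoxygermacra-2,4,11(13)-trien-12,6-olide
Conditions: CrCl2 (8 equiv), THF (2 mM, syringe pump), rt
Reagents that add atoms: none
Why: Intramolecular Nozaki–Hiyama allylation under high dilution: divalent chromium inserts only into the allylic bromide, and the allylchromium adds through its γ-carbon (C7) to the aldehyde in a chair transition state on the butenolide face opposite to the C6–C5 bond, which sets the trans-lactone (7R), the 7,8-anti carbinol (8S) and the exocyclic methylene in the ring-closing event.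

**Step 12**
Reactants: 20; 21 angelic acid
Product: 23 CNP0122132.1, (4Z,6R,7R,8S,10R)-15-acetoxy-8-[(Z)-2-methylbut-2-enoyloxy]-1-oxo-3,10-epoxygermacra-2,4,11(13)-trien-12,6-olide, via mixed anhydride 22 (not isolated)
Conditions: 21, 2,4,6-Cl3C6H2COCl, Et3N, toluene, rt; then 20, 80 °C
Reagents that add atoms: none
Why: Acyl transfer from the preformed angelic 2,4,6-trichlorobenzoic mixed anhydride (Yamaguchi-type esterification run without DMAP) acylates the hindered C8 alcohol at the less hindered angeloyl carbonyl, with retention at C8 and without Z-to-E isomerisation to the tiglate.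

**Compound list**
1 | tert-butyldimethyl(prop-2-yn-1-yloxy)silane | C#CCO[Si](C)(C)C(C)(C)C | starting material
2 | ethyl formate | CCOC=O | starting material
3 | lithium 3-(TBS-oxy)prop-1-yn-1-ide (lithium acetylide of 1) | [Li]C#CCO[Si](C)(C)C(C)(C)C | intermediate
4 | 1,7-bis(TBS-oxy)hepta-2,5-diyn-4-ol | CC(C)(C)[Si](C)(C)OCC#CC(O)C#CCO[Si](C)(C)C(C)(C)C | intermediate
5 | disodium bis(alkenyl)alanate from 4 (C2 and C6 aluminated, one aluminium also bound to the carbinol oxygen) | CC(C)(C)[Si](C)(C)OCC1=CC(O[Al-]1(OCCOC)OCCOC)/C=C(/CO[Si](C)(C)C(C)(C)C)[Al-]([H])(OCCOC)OCCOC.[Na+].[Na+] | intermediate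
6 | (2Z,5Z)-1,7-bis(TBS-oxy)-2,6-diiodohepta-2,5-dien-4-ol | CC(C)(C)[Si](C)(C)OC/C(I)=C/C(O)/C=C(I)/CO[Si](C)(C)C(C)(C)C | intermediate
7 | (S)-3-(TBS-oxymethyl)-5-[(Z)-3-(TBS-oxy)-2-iodoprop-1-en-1-yl]furan-2(5H)-one | O=C1O[C@H](/C=C(I)/CO[Si](C)(C)C(C)(C)C)C=C1CO[Si](C)(C)C(C)(C)C | intermediate
8 | (E)-3-methylpent-2-en-4-yn-1-ol | C#C/C(C)=C/CO | starting material
9 | [(2S,3S)-3-ethynyl-3-methyloxiran-2-yl]methanol | OC[C@@H]1O[C@@]1(C)C#C | intermediate
10 | (R)-3-methylpent-4-yne-1,3-diol | C#C[C@](C)(O)CCO | intermediate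
11 | (R)-3-hydroxy-3-methylpent-4-ynal | C#C[C@](C)(O)CC=O | intermediate
12 | (R)-5,5-dimethoxy-3-methylpent-1-yn-3-ol | C#C[C@](C)(O)CC(OC)OC | intermediate
13 | γ-hydroxy ynone: (R)-3-(TBS-oxymethyl)-5-[(1Z,6R)-6-hydroxy-8,8-dimethoxy-6-methyl-3-oxo-2-(TBS-oxymethyl)oct-1-en-4-yn-1-yl]furan-2(5H)-one | O=C1O[C@H](/C=C(/CO[Si](C)(C)C(C)(C)C)C(=O)C#C[C@](C)(O)CC(OC)OC)C=C1CO[Si](C)(C)C(C)(C)C | intermediate
14 | enaminone: the (4E)-5-diethylamino-octa-1,4-dienyl analogue of 13 (Et2NH added to the ynone β-carbon) | O=C1O[C@H](/C=C(/CO[Si](C)(C)C(C)(C)C)C(=O)/C=C(/N(CC)CC)[C@](C)(O)CC(OC)OC)C=C1CO[Si](C)(C)C(C)(C)C | intermediate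
15 | (R)-3-(TBS-oxymethyl)-5-{(Z)-2-[(R)-5-(2,2-dimethoxyethyl)-5-methyl-4-oxo-4,5-dihydrofuran-2-yl]-3-(TBS-oxy)prop-1-en-1-yl}furan-2(5H)-one | O=C1O[C@H](/C=C(/CO[Si](C)(C)C(C)(C)C)C2=CC(=O)[C@@](C)(CC(OC)OC)O2)C=C1CO[Si](C)(C)C(C)(C)C | intermediate
16 | C13,C15-diol corresponding to 15 (both silyl ethers removed) | O=C1O[C@H](/C=C(/CO)C2=CC(=O)[C@@](C)(CC(OC)OC)O2)C=C1CO | intermediate
17 | [(R)-5-{(Z)-3-acetoxy-2-[(R)-5-(2,2-dimethoxyethyl)-5-methyl-4-oxo-4,5-dihydrofuran-2-yl]prop-1-en-1-yl}-2-oxo-2,5-dihydrofuran-3-yl]methyl acetate | O=C1O[C@H](/C=C(/COC(C)=O)C2=CC(=O)[C@@](C)(CC(OC)OC)O2)C=C1COC(C)=O | intermediate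
18 | (Z)-3-[(R)-4-(bromomethyl)-5-oxo-2,5-dihydrofuran-2-yl]-2-[(R)-5-(2,2-dimethoxyethyl)-5-methyl-4-oxo-4,5-dihydrofuran-2-yl]allyl acetate | O=C1O[C@H](/C=C(/COC(C)=O)C2=CC(=O)[C@@](C)(CC(OC)OC)O2)C=C1CBr | intermediate
19 | (Z)-3-[(R)-4-(bromomethyl)-5-oxo-2,5-dihydrofuran-2-yl]-2-[(R)-5-methyl-4-oxo-5-(2-oxoethyl)-4,5-dihydrofuran-2-yl]allyl acetate | O=C1O[C@H](/C=C(/COC(C)=O)C2=CC(=O)[C@@](C)(CC=O)O2)C=C1CBr | intermediate
20 | (4Z,6R,7R,8S,10R)-15-acetoxy-8-hydroxy-1-oxo-3,10-epoxygermacra-2,4,11(13)-trien-12,6-olide | C=C1C(=O)O[C@@H]2/C=C(/COC(C)=O)C3=CC(=O)[C@@](C)(C[C@H](O)[C@@H]12)O3 | intermediate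
21 | angelic acid, (Z)-2-methylbut-2-enoic acid | C/C=C(/C)C(=O)O | starting material
22 | (Z)-2-methylbut-2-enoic 2,4,6-trichlorobenzoic anhydride | C/C=C(/C)C(=O)OC(=O)c1c(Cl)cc(Cl)cc1Cl | intermediate
23 | CNP0122132.1, (4Z,6R,7R,8S,10R)-15-acetoxy-8-angeloyloxy-1-oxo-3,10-epoxygermacra-2,4,11(13)-trien-12,6-olide | C=C1C(=O)O[C@@H]2/C=C(/COC(C)=O)C3=CC(=O)[C@@](C)(C[C@H](OC(=O)/C(C)=C\C)[C@@H]12)O3 | target

**Totals**
Total step count: 12. Longest linear sequence: 9 steps (steps 1, 2, 3, 7, 8, 9, 10, 11, 12; the branch through steps 4, 5, 6 is equally long).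

**Three steps most likely to fail**

Step 3 (the proposed new desymmetrisation; risks are low enantioselectivity or over-carbonylation). The fallback uses known chemistry only, sets out from 6 and comes back at 15. Carbonylation of 6 with achiral Pd(PPh3)4, CO (1 atm) and K2CO3, the established lactonisation of (Z)-3-iodoallylic alcohols, gives the racemic butenolide, that is 7 together with its enantiomer (R)-3-(TBS-oxymethyl)-5-[(Z)-3-(TBS-oxy)-2-iodoprop-1-en-1-yl]furan-2(5H)-one F1. The racemate is taken through step 7 with enantiopure 12; there F1 gives the C6-epimeric ynone F2, the C6-epimeric enaminone F3 and the C6-epimeric furanone F4. F4 is a diastereomer of 15 and is removed by chromatography, so the route is rejoined at 15 at the cost of half the material.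

Step 9 (selective bromide exchange at C13 in the presence of the C15 acetate). The fallback sets out from 17 and comes back at 18. DABCO (20 mol %) with NaHCO3 in aqueous THF hydrolyses only the butenolide-bound acetate by nucleophilic SN2′/SN2′ catalysis and gives the 3-hydroxymethyl butenolide with the C15 acetate intact F5. An Appel reaction (CBr4, PPh3, CH2Cl2, 0 °C) then converts F5 into 18.

Step 11 (ten-membered ring closure by allylation; risks are oligomers or the wrong C7/C8 configuration). The fallback reverses the order of the two C–C events, so that C7 and C8 are set in an intermolecular Barbier addition with acyclic stereocontrol. It sets out from 7 and from 10 (oxidised to 11 as in step 6, without acetalisation) and comes back at 23.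
- 7 is desilylated with Et3N·3HF to (S)-3-(hydroxymethyl)-5-[(Z)-3-hydroxy-2-iodoprop-1-en-1-yl]furan-2(5H)-one F6.
- F6 is acetylated (Ac2O, pyridine) to the diacetate F7 and converted with MgBr2·OEt2 into (S)-(Z)-3-[4-(bromomethyl)-5-oxo-2,5-dihydrofuran-2-yl]-2-iodoallyl acetate F8; here the C15 acetate is on an unactivated iodoalkene.
- Zinc-mediated Barbier addition of F8 to 11 (Zn dust, aq NH4Cl, THF) gives the seco α-methylene lactone diol with the target configuration at C6, C7, C8 and C10 F9.
- The secondary alcohol of F9 is acylated with 22 (from 21, as in step 12) to the seco angelate F10.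
- Carbonylative Sonogashira ring closure under high dilution (PdCl2(PPh3)2, CuI, Et3N, CO) gives the ten-membered γ-hydroxy ynone F11.
- (p-CF3C6H4)3PAuCl/AgOTf in toluene effects the transannular furanone formation and delivers 23.

**Further compounds**
F1 | step 3 | (R)-3-(TBS-oxymethyl)-5-[(Z)-3-(TBS-oxy)-2-iodoprop-1-en-1-yl]furan-2(5H)-one (enantiomer of 7) | O=C1O[C@@H](/C=C(I)/CO[Si](C)(C)C(C)(C)C)C=C1CO[Si](C)(C)C(C)(C)C
F2 | step 3 | C6-epimer of ynone 13 (lactone carbon S, carbinol R) | O=C1O[C@@H](/C=C(/CO[Si](C)(C)C(C)(C)C)C(=O)C#C[C@](C)(O)CC(OC)OC)C=C1CO[Si](C)(C)C(C)(C)C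
F3 | step 3 | C6-epimer of enaminone 14 | O=C1O[C@@H](/C=C(/CO[Si](C)(C)C(C)(C)C)C(=O)/C=C(/N(CC)CC)[C@](C)(O)CC(OC)OC)C=C1CO[Si](C)(C)C(C)(C)C
F4 | step 3 | C6-epimer of furanone 15 (lactone carbon S, furanone carbon R) | O=C1O[C@@H](/C=C(/CO[Si](C)(C)C(C)(C)C)C2=CC(=O)[C@@](C)(CC(OC)OC)O2)C=C1CO[Si](C)(C)C(C)(C)C
F5 | step 9 | (Z)-2-[(R)-5-(2,2-dimethoxyethyl)-5-methyl-4-oxo-4,5-dihydrofuran-2-yl]-3-[(R)-4-(hydroxymethyl)-5-oxo-2,5-dihydrofuran-2-yl]allyl acetate | O=C1O[C@H](/C=C(/COC(C)=O)C2=CC(=O)[C@@](C)(CC(OC)OC)O2)C=C1CO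
F6 | step 11 | (S)-3-(hydroxymethyl)-5-[(Z)-3-hydroxy-2-iodoprop-1-en-1-yl]furan-2(5H)-one | O=C1O[C@H](/C=C(I)/CO)C=C1CO
F7 | step 11 | [(S)-5-[(Z)-3-acetoxy-2-iodoprop-1-en-1-yl]-2-oxo-2,5-dihydrofuran-3-yl]methyl acetate | O=C1O[C@H](/C=C(I)/COC(C)=O)C=C1COC(C)=O
F8 | step 11 | (Z)-3-[(S)-4-(bromomethyl)-5-oxo-2,5-dihydrofuran-2-yl]-2-iodoallyl acetate | O=C1O[C@H](/C=C(I)/COC(C)=O)C=C1CBr
F9 | step 11 | seco α-methylene-γ-butyrolactone diol (C6-bound Z-iodoalkene with C15 acetate, C8 secondary alcohol, C10 tertiary propargylic alcohol, terminal alkyne; configured as in 23) | C=C1C(=O)O[C@H](/C=C(I)/COC(C)=O)[C@H]1[C@@H](O)C[C@@](C)(O)C#C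
F10 | step 11 | C8 angelate of F9 | C=C1C(=O)O[C@H](/C=C(I)/COC(C)=O)[C@H]1[C@@H](OC(=O)/C(C)=C\C)C[C@@](C)(O)C#C
F11 | step 11 | ten-membered γ-hydroxy ynone (C3 ketone, C1≡C2 alkyne, C10 tertiary alcohol, C8 angelate, trans-fused α-methylene lactone) | C=C1C(=O)O[C@@H]2/C=C(/COC(C)=O)C(=O)C#C[C@](C)(O)C[C@H](OC(=O)/C(C)=C\C)[C@@H]12
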